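**Retrosynthetic overview**
1. Feature: ring C (O1–C2–C3–C4–C4a–C8a) is read as the [4+2] adduct of the ortho-quinone methide of ring A (O1=C8a–C4a=C4) and an E alkene (C2=C3). The trans C2-aryl/C3-oxygen pair reflects that E geometry, and boron stands in for the C3 oxygen.
2. Endgame disconnections: the 7-O–Si bond (fluoride), then C3–OH back to C3–B(pin) (oxidation with retention).
3. Key disconnection: C4–C3 and O1–C2 by an acid-catalysed asymmetric oxa-[4+2]. Ring C is the only ring formed; rings A and B come in as bought arenes.
4. Diene precursor: a salicyl alcohol from 5-methoxyresorcinol by two directed lithiations (prenyl at C8, formyl carbon = C4), MOM removal, 7-O-silylation and reduction. The mirror-symmetric 2-prenyl arene leaves only one possible formylation site.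
5. Dienophile: (E)-2-(4-hydroxyphenyl)vinyl pinacol boronate from 4-hydroxybenzaldehyde (silylation, boron-Wittig, desilylation). The 4'-OH is left free as a second contact point for the catalyst.

Key step: step 10

The facial sense of the acid is not asserted; its two enantiomers are equally available, and the one that proves to give the (2S,3S) cycloadduct is used.

**Step 1**
Reactants: 1 5-methoxyresorcinol
Product: 2 1-methoxy-3,5-bis(methoxymethoxy)benzene
Conditions: MOMCl (2.6 equiv), i-Pr2NEt (3 equiv), CH2Cl2, 0 °C to rt
Reagents that add atoms: chloromethyl methyl ether, COCCl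
Why: Base-mediated O-alkylation (MOM acetal formation) of both equivalent phenols is routine and puts the two strongest directing groups on the ring for the lithiations that follow.

**Step 2**
Reactants: 2 1-methoxy-3,5-bis(methoxymethoxy)benzene; 3 prenyl bromide (1-bromo-3-methylbut-2-ene)
Product: 5 5-methoxy-1,3-bis(methoxymethoxy)-2-(3-methylbut-2-en-1-yl)benzene, via aryllithium 4 (not isolated)
Conditions: n-BuLi (1.1 equiv), THF, 0 °C to rt; then 3 (1.3 equiv), −78 °C to rt
Reagents that add atoms: none
Why: Directed ortho-metalation removes the C–H flanked by the two chelating OMOM groups, which outrank OMe as directors, and the aryllithium displaces the primary allylic bromide by SN2, so the prenyl group lands on the future C8 of a mirror-symmetric arene.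

**Step 3**
Reactants: 5 5-methoxy-1,3-bis(methoxymethoxy)-2-(3-methylbut-2-en-1-yl)benzene
Product: 7 6-methoxy-2,4-bis(methoxymethoxy)-3-(3-methylbut-2-en-1-yl)benzaldehyde, via aryllithium 6 (not isolated)
Conditions: n-BuLi (1.2 equiv), THF, −10 to 0 °C; DMF (3 equiv), 0 °C to rt; H2O
Reagents that add atoms: N,N-dimethylformamide, CN(C)C=O
Why: A second directed ortho-metalation followed by DMF formylation acts on the two remaining ring C–H bonds, which are equivalent by symmetry and each flanked by OMOM and OMe, so only one aldehyde can form, and ring lithiation without a diamine additive at or below 0 °C should outrun removal of the allylic benzylic hydrogens.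

**Step 4**
Reactants: 7 6-methoxy-2,4-bis(methoxymethoxy)-3-(3-methylbut-2-en-1-yl)benzaldehyde
Product: 8 2,4-dihydroxy-6-methoxy-3-(3-methylbut-2-en-1-yl)benzaldehyde
Conditions: HCl (cat.), MeOH, 35 °C, stopped at full conversion
Reagents that add atoms: none
Why: Acid-catalysed transacetalisation to methanol (MOM cleavage) is fast for the ether beside the carbonyl and still mild for the para one, while dilute acid at this temperature does not protonate the trisubstituted alkene and the formyl group tempers the phenols, so chroman closure onto the prenyl group should not occur.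

**Step 5**
Reactants: 8 2,4-dihydroxy-6-methoxy-3-(3-methylbut-2-en-1-yl)benzaldehyde
Product: 9 4-(tert-butyldimethylsilyloxy)-2-hydroxy-6-methoxy-3-(3-methylbut-2-en-1-yl)benzaldehyde
Conditions: TBSCl (1.05 equiv), imidazole (2 equiv), CH2Cl2, 0 °C
Reagents that add atoms: tert-butyldimethylsilyl chloride, CC(C)(C)[Si](C)(C)Cl
Why: The silylation is chemoselective because the 2-OH (future O1) is hydrogen-bonded to the formyl oxygen and flanked on both sides, so one equivalent of TBSCl goes to the more acidic, free 4-OH (future 7-O).

**Step 6**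
Reactants: 9 4-(tert-butyldimethylsilyloxy)-2-hydroxy-6-methoxy-3-(3-methylbut-2-en-1-yl)benzaldehyde
Product: 10 5-(tert-butyldimethylsilyloxy)-2-(hydroxymethyl)-3-methoxy-6-(3-methylbut-2-en-1-yl)phenol
Conditions: NaBH4 (1 equiv), THF/EtOH, −10 °C, 20 min; pH 7 phosphate buffer; used crude at once
Reagents that add atoms: none
Why: Borohydride 1,2-reduction of the aldehyde leaves the alkene and silyl ether alone, and low temperature, short contact and a neutral buffered quench keep the electron-rich phenoxide from expelling the benzylic oxygen, which would lead to over-reduction or self-condensation.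

**Step 7**
Reactants: 11 4-hydroxybenzaldehyde
Product: 12 4-(tert-butyldimethylsilyloxy)benzaldehyde
Conditions: TBSCl (1.1 equiv), imidazole (2 equiv), CH2Cl2, rt
Reagents that add atoms: tert-butyldimethylsilyl chloride, CC(C)(C)[Si](C)(C)Cl
Why: Standard imidazole-promoted silylation masks the acidic phenol, which would otherwise quench the carbanion of the next step.

**Step 8**
Reactants: 12 4-(tert-butyldimethylsilyloxy)benzaldehyde; 13 bis[(pinacolato)boryl]methane
Product: 15 (E)-2-[4-(tert-butyldimethylsilyloxy)phenyl]vinylboronic acid pinacol ester, via lithiated diborylmethane 14 (not isolated)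
Conditions: 2,2,6,6-tetramethylpiperidine (1.25 equiv), n-BuLi (1.2 equiv), THF, 0 °C; 13 (1.2 equiv), 0 °C; 12, −78 °C to rt
Reagents that add atoms: none
Why: In this boron-Wittig olefination the boron-stabilised carbanion adds to the aldehyde and the β-alkoxy gem-diboronate loses a boron–oxygen pair by syn elimination through the less crowded arrangement, which gives the E alkenyl boronate.

**Step 9**
Reactants: 15 (E)-2-[4-(tert-butyldimethylsilyloxy)phenyl]vinylboronic acid pinacol ester
Product: 16 (E)-2-(4-hydroxyphenyl)vinylboronic acid pinacol ester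
Conditions: TBAF (1.1 equiv), AcOH (1.1 equiv), THF, 0 °C
Reagents that add atoms: none
Why: Fluoride cleavage of the aryl silyl ether, buffered with acetic acid, is fast at 0 °C, leaves the pinacol boronate and the E alkene untouched, and frees the 4-OH that the catalyst of step 10 is meant to bind.

**Step 10**
Reactants: 10 5-(tert-butyldimethylsilyloxy)-2-(hydroxymethyl)-3-methoxy-6-(3-methylbut-2-en-1-yl)phenol; 16 (E)-2-(4-hydroxyphenyl)vinylboronic acid pinacol ester
Product: 18 (2S,3S)-7-(tert-butyldimethylsilyloxy)-2-(4-hydroxyphenyl)-5-methoxy-8-(3-methylbut-2-en-1-yl)-3-(4,4,5,5-tetramethyl-1,3,2-dioxaborolan-2-yl)chroman (2,3-trans), via ortho-quinone methide 17 (not isolated)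
Conditions: 3,3'-bis(2,4,6-triisopropylphenyl)-1,1'-binaphthyl-2,2'-diyl hydrogen phosphate (10 mol %, the enantiomer that delivers (2S,3S)-18), 16 (3 equiv), 4 Å MS, toluene/CH2Cl2, −20 °C; 10 added by syringe pump over 10 h
Reagents that add atoms: none
Why: Proposed new method: the acid protonates the benzylic OH of 10, the 5-OMe and 7-OSi donors expel water, and ortho-quinone methide 17 (O1=C8a–C4a=C4) stays bound through O1 to the acidic site of the chiral phosphate while the phosphoryl oxygen holds the free 4'-OH of 16, after which electrophilic C4 bonds to the boron-bearing alkene carbon (C3) as charge builds on the benzylic carbon (C2), which O1 captures in an asynchronous inverse-demand oxa-[4+2]. The closest known reaction types are the chiral phosphoric acid catalysed [4+2] cycloadditions of ortho-quinone methides made in situ from ortho-hydroxybenzyl alcohols with styrenes and hydroxystyrenes, and the related Povarov reactions of E β-substituted 4-hydroxystyrenes, whereas a β-boryl dienophile and a methide unsubstituted at C4 are untested. Ring C closes by cycloaddition, with C4–C3 and O1–C2 made in one operation. C2 and C3 are set relative to each other by suprafacial addition to the E alkene (aryl and boron trans, and a short-lived open intermediate would still close to the diequatorial trans ring), and their absolute sense comes from the catalyst, whose two-point binding fixes both the open face of 17 and the endo or exo placement of the aryl group, both of which matter because C4 is not stereogenic. Regiochemistry follows from the charge at C2 being stabilised by the 4-hydroxyphenyl ring and by C–B hyperconjugation, and chemoselectivity over the prenyl alkene and over Friedel–Crafts attack at C6 of ring A rests on the hydrogen-bond-activated vinylogous phenol being the best nucleophile present, on its threefold excess and on the slow addition of 10. The 7-O-silyl group blocks the para-quinone methide tautomer, and the pinacol ester, which does not exchange ligands with phenols or phosphate, should suppress alkenyl transfer from boron and loss of boron from the β-boryl cation.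

**Step 11**
Reactants: 18 (2S,3S)-3-boryl chroman described in step 10
Product: 19 (2R,3S)-7-(tert-butyldimethylsilyloxy)-2-(4-hydroxyphenyl)-5-methoxy-8-(3-methylbut-2-en-1-yl)chroman-3-ol
Conditions: NaBO3·4H2O (4 equiv), THF/H2O, 0 °C to rt, 2 h, argon
Reagents that add atoms: sodium perborate tetrahydrate, [Na+].[O-]OB=O.O.O.O.O
Why: In this boronate oxidation hydroperoxide from perborate adds to boron and C3 migrates from boron to oxygen with retention, so the trans relation and absolute configuration carry over (the descriptors change to 2R,3S only through the priority change), while the weakly basic medium and short time spare the prenyl alkene and limit β-elimination across C3–C2 and epimerisation at C2.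

**Step 12**
Reactants: 19 (2R,3S)-7-(tert-butyldimethylsilyloxy)-2-(4-hydroxyphenyl)-5-methoxy-8-(3-methylbut-2-en-1-yl)chroman-3-ol
Product: 20 8-prenylafzelechin 5-methyl ether, (2R,3S)-2-(4-hydroxyphenyl)-5-methoxy-8-(3-methylbut-2-en-1-yl)chroman-3,7-diol
Conditions: TBAF (1.2 equiv), AcOH (1.2 equiv), THF, 0 °C
Reagents that add atoms: none
Why: Buffered fluoride desilylation removes the last protecting group without acid, which could close the 7-OH onto the prenyl group, and without free base, which could epimerise C2 through ring opening, so neither stereocentre is touched.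

**Compound list**
1 | 5-methoxyresorcinol | COc1cc(O)cc(O)c1 | starting material
2 | 1-methoxy-3,5-bis(methoxymethoxy)benzene | COCOc1cc(OC)cc(OCOC)c1 | intermediate
3 | prenyl bromide | CC(C)=CCBr | starting material
4 | [4-methoxy-2,6-bis(methoxymethoxy)phenyl]lithium | [Li]c1c(OCOC)cc(OC)cc1OCOC | intermediate
5 | 5-methoxy-1,3-bis(methoxymethoxy)-2-(3-methylbut-2-en-1-yl)benzene | COCOc1cc(OC)cc(OCOC)c1CC=C(C)C | intermediate
6 | [6-methoxy-2,4-bis(methoxymethoxy)-3-(3-methylbut-2-en-1-yl)phenyl]lithium | [Li]c1c(OC)cc(OCOC)c(CC=C(C)C)c1OCOC | intermediate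
7 | 6-methoxy-2,4-bis(methoxymethoxy)-3-(3-methylbut-2-en-1-yl)benzaldehyde | O=Cc1c(OC)cc(OCOC)c(CC=C(C)C)c1OCOC | intermediate
8 | 2,4-dihydroxy-6-methoxy-3-(3-methylbut-2-en-1-yl)benzaldehyde | O=Cc1c(OC)cc(O)c(CC=C(C)C)c1O | intermediate
9 | 4-(tert-butyldimethylsilyloxy)-2-hydroxy-6-methoxy-3-(3-methylbut-2-en-1-yl)benzaldehyde | O=Cc1c(OC)cc(O[Si](C)(C)C(C)(C)C)c(CC=C(C)C)c1O | intermediate
10 | 5-(tert-butyldimethylsilyloxy)-2-(hydroxymethyl)-3-methoxy-6-(3-methylbut-2-en-1-yl)phenol | COc1cc(O[Si](C)(C)C(C)(C)C)c(CC=C(C)C)c(O)c1CO | intermediate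
11 | 4-hydroxybenzaldehyde | O=Cc1ccc(O)cc1 | starting material
12 | 4-(tert-butyldimethylsilyloxy)benzaldehyde | CC(C)(C)[Si](C)(C)Oc1ccc(C=O)cc1 | intermediate
13 | bis[(pinacolato)boryl]methane | CC1(C)OB(CB2OC(C)(C)C(C)(C)O2)OC1(C)C | starting material
14 | lithio-bis[(pinacolato)boryl]methane | [Li]C(B1OC(C)(C)C(C)(C)O1)B1OC(C)(C)C(C)(C)O1 | intermediate
15 | (E)-2-[4-(tert-butyldimethylsilyloxy)phenyl]vinylboronic acid pinacol ester | CC1(C)OB(/C=C/c2ccc(O[Si](C)(C)C(C)(C)C)cc2)OC1(C)C | intermediate
16 | (E)-2-(4-hydroxyphenyl)vinylboronic acid pinacol ester | CC1(C)OB(/C=C/c2ccc(O)cc2)OC1(C)C | intermediate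
17 | 3-(tert-butyldimethylsilyloxy)-5-methoxy-6-methylidene-2-(3-methylbut-2-en-1-yl)cyclohexa-2,4-dien-1-one (ortho-quinone methide) | C=C1C(=O)C(CC=C(C)C)=C(O[Si](C)(C)C(C)(C)C)C=C1OC | intermediate
18 | (2S,3S)-7-(tert-butyldimethylsilyloxy)-2-(4-hydroxyphenyl)-5-methoxy-8-(3-methylbut-2-en-1-yl)-3-(pinacolboryl)chroman, 2,3-trans | COc1cc(O[Si](C)(C)C(C)(C)C)c(CC=C(C)C)c2c1C[C@H](B1OC(C)(C)C(C)(C)O1)[C@@H](c1ccc(O)cc1)O2 | intermediate
19 | (2R,3S)-7-(tert-butyldimethylsilyloxy)-2-(4-hydroxyphenyl)-5-methoxy-8-(3-methylbut-2-en-1-yl)chroman-3-ol | COc1cc(O[Si](C)(C)C(C)(C)C)c(CC=C(C)C)c2c1C[C@H](O)[C@@H](c1ccc(O)cc1)O2 | intermediate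
20 | 8-prenylafzelechin 5-methyl ether, (2R,3S) | COc1cc(O)c(CC=C(C)C)c2c1C[C@H](O)[C@@H](c1ccc(O)cc1)O2 | target

**Step count**
- Total: 12 steps.
- Longest linear sequence: 9 steps (steps 1–6, then 10–12).

**Steps most likely to fail**

**1. Step 10.**
- Capture of the methide by the boron-bearing alkene may be sluggish. Self-condensation through C6 of ring A, or oligomerisation, would then take over.
- Boron may be lost from the open cationic intermediate, or the dienophile may undergo protodeboronation.
- The catalyst may not discriminate the alkene faces well enough.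

The fallback uses known chemistry. It sets out from aldehyde 9 and silyl boronate 15 and rejoins the route at target 20. Oxidative cleavage of the pinacol ester of 15 (NaIO4, NH4OAc, acetone/H2O) gives (E)-2-[4-(tert-butyldimethylsilyloxy)phenyl]vinylboronic acid F1. Amine-promoted Petasis-type condensation of F1 with 9 (Bn2NH, dioxane, 90 °C) proceeds by iminium formation, alkenyl transfer from the phenoxide-bound boronate, loss of amine and oxa-6π closure. It gives racemic 7-(tert-butyldimethylsilyloxy)-2-[4-(tert-butyldimethylsilyloxy)phenyl]-5-methoxy-8-(3-methylbut-2-en-1-yl)-2H-chromene F2. Copper-catalysed enantioselective protoboration is then run as a kinetic resolution (CuCl, 1,2-bis[(2R,5R)-2,5-diphenylphospholan-1-yl]ethane or its mirror image as needed, NaOt-Bu, bis(pinacolato)diboron 0.6 equiv, MeOH, THF). It places boron on C3 anti to the C2 aryl group of the fast-reacting (2S) enantiomer and ignores the unconjugated prenyl alkene. The product is the (2S,3S)-7,4'-bis-O-TBS 3-(pinacolboryl)flavan F3, and the slow-reacting enantiomer is separated. NaBO3 oxidation gives the (2R,3S)-7,4'-bis-O-TBS flavan-3-ol F4, and TBAF/AcOH gives 20.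

**2. Step 6.**
- The phenoxide may expel the benzylic oxygen during reduction, which would over-reduce the benzylic position.
- The product may self-condense on work-up and concentration.

The fallback brings C4 in at the alcohol oxidation level as a storable boron-tethered derivative. It sets out from 5 and rejoins at 10. Acid methanolysis of 5 gives 5-methoxy-2-(3-methylbut-2-en-1-yl)resorcinol F5. Statistical monosilylation (TBSCl 1 equiv, imidazole) gives 3-(tert-butyldimethylsilyloxy)-5-methoxy-2-(3-methylbut-2-en-1-yl)phenol F6. Boronic-acid-templated ortho-hydroxymethylation (PhB(OH)2, paraformaldehyde, cat. EtCO2H, toluene, reflux, water removal) can reach only the one free ortho carbon, C4a. It gives 7-(tert-butyldimethylsilyloxy)-5-methoxy-8-(3-methylbut-2-en-1-yl)-2-phenyl-4H-1,3,2-benzodioxaborinine F7. Ester exchange with pinacol in toluene releases 10 in neutral solution, and this solution is fed directly into step 10.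

**3. Step 3.**
- Deprotonation at the allylic benzylic CH2 may compete with ring lithiation.
- The alkene may isomerise into conjugation.
- Ring lithiation may be incomplete.

The fallback replaces C–H deprotonation by halogen–metal exchange. It sets out from 5 and rejoins at aryllithium 6. Electrophilic bromination of the very electron-rich ring (NBS, MeCN, −30 °C) is expected to be much faster than attack on the trisubstituted alkene and is regiochemically unambiguous by symmetry. It gives 2-bromo-1-methoxy-3,5-bis(methoxymethoxy)-4-(3-methylbut-2-en-1-yl)benzene F8. Bromine–lithium exchange (n-BuLi, THF, −78 °C) is far faster than any deprotonation and gives 6, which is quenched with DMF as in step 3.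

**Further compounds**
F1 | step 10 | (E)-2-[4-(tert-butyldimethylsilyloxy)phenyl]vinylboronic acid | OB(O)/C=C/c1ccc(O[Si](C)(C)C(C)(C)C)cc1
F2 | step 10 | rac-7-(tert-butyldimethylsilyloxy)-2-[4-(tert-butyldimethylsilyloxy)phenyl]-5-methoxy-8-(3-methylbut-2-en-1-yl)-2H-chromene | COc1cc(O[Si](C)(C)C(C)(C)C)c(CC=C(C)C)c2c1C=CC(c1ccc(O[Si](C)(C)C(C)(C)C)cc1)O2
F3 | step 10 | (2S,3S)-7,4'-bis-O-TBS 3-(pinacolboryl)flavan, 2,3-trans | COc1cc(O[Si](C)(C)C(C)(C)C)c(CC=C(C)C)c2c1C[C@H](B1OC(C)(C)C(C)(C)O1)[C@@H](c1ccc(O[Si](C)(C)C(C)(C)C)cc1)O2
F4 | step 10 | (2R,3S)-7,4'-bis-O-TBS flavan-3-ol | COc1cc(O[Si](C)(C)C(C)(C)C)c(CC=C(C)C)c2c1C[C@H](O)[C@@H](c1ccc(O[Si](C)(C)C(C)(C)C)cc1)O2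
F5 | step 6 | 5-methoxy-2-(3-methylbut-2-en-1-yl)resorcinol | COc1cc(O)c(CC=C(C)C)c(O)c1
F6 | step 6 | 3-(tert-butyldimethylsilyloxy)-5-methoxy-2-(3-methylbut-2-en-1-yl)phenol | COc1cc(O)c(CC=C(C)C)c(O[Si](C)(C)C(C)(C)C)c1
F7 | step 6 | 7-(tert-butyldimethylsilyloxy)-5-methoxy-8-(3-methylbut-2-en-1-yl)-2-phenyl-4H-1,3,2-benzodioxaborinine | COc1cc(O[Si](C)(C)C(C)(C)C)c(CC=C(C)C)c2OB(c3ccccc3)OCc12
F8 | step 3 | 2-bromo-1-methoxy-3,5-bis(methoxymethoxy)-4-(3-methylbut-2-en-1-yl)benzene | Brc1c(OC)cc(OCOC)c(CC=C(C)C)c1OCOC
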